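## Retrosynthetic overview

1. The strategy rests on the 1,2-dioxolane (O1–O2–C3–C4–C5): C3 and C5 are both fully substituted C–O stereocentres whose carbon arms differ only as CH3 versus CH2R, so each is set by a tartrate-controlled epoxide and passed on by an invertive C–O displacement.
2. The acid comes from a one-carbon homologation (Wittig, hydrolysis, Pinnick) of the C3 carbaldehyde, itself from periodate cleavage of a 1,2-diol arm on C3.
3. The dioxolane, the only ring kept, comes from 5-exo opening of a C3 trisubstituted epoxy alcohol by the C5 tertiary hydroperoxide, unmasked from its peroxyketal.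
4. The C5–OOH group comes from invertive perhydrolysis of a 2,2-disubstituted oxetane (Sharpless epoxide, hydride opening, cyclisation); the C3 epoxide comes from HWE olefination, reduction and a second Sharpless epoxidation on the β-peroxy methyl ketone.
5. The chain comes from (R)-citronellal (alkyne, ozonolysis, Julia–Kocienski with a Johnson–Claisen-derived sulfone, Negishi carboalumination). Ring order: oxirane (step 9), oxetane (step 12), oxirane (step 20), 1,2-dioxolane (step 21).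

Key step: step 21

Assumption: L-(+)-diethyl tartrate epoxidises these (E)-3-methylalk-2-en-1-ols (larger 3-substituent trans to CH2OH) in the same facial sense as geraniol, giving (2S,3S)-epoxides; anhydrous ethereal H2O2 is used in step 13.

## Route

Step 1
Reactants: 1 rac-1-phenylprop-2-en-1-ol
Product: 2 ethyl (4E)-5-phenylpent-4-enoate
Conditions: MeC(OEt)3 (5 equiv), EtCO2H (cat.), 140 °C, EtOH distilled off
Reagents that add atoms: triethyl orthoacetate, CC(OCC)(OCC)OCC
Why: Johnson–Claisen rearrangement of the ketene acetal through a chair transition state with phenyl equatorial should give the E-styrenyl ester, and the carbinol centre is destroyed, so racemic 1 suffices.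

Step 2
Reactants: 2 ethyl (4E)-5-phenylpent-4-enoate
Product: 3 (4E)-5-phenylpent-4-en-1-ol
Conditions: LiAlH4, THF, 0 °C
Reagents that add atoms: none
Why: Ester reduction by LiAlH4 should leave the styrene, which is not conjugated to the carbonyl, untouched.

Step 3
Reactants: 3 (4E)-5-phenylpent-4-en-1-ol
Product: 4 1-phenyl-5-{[(4E)-5-phenylpent-4-en-1-yl]sulfanyl}-1H-tetrazole
Conditions: 1-phenyl-1H-tetrazole-5-thiol, PPh3, DIAD, THF, 0 °C → rt
Reagents that add atoms: 1-phenyl-1H-tetrazole-5-thiol, Sc1nnnn1-c1ccccc1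
Why: Mitsunobu thioetherification of an unhindered primary alcohol with the acidic tetrazolethiol is reliable.

Step 4
Reactants: 4 1-phenyl-5-{[(4E)-5-phenylpent-4-en-1-yl]sulfanyl}-1H-tetrazole
Product: 5 1-phenyl-5-{[(4E)-5-phenylpent-4-en-1-yl]sulfonyl}-1H-tetrazole
Conditions: (NH4)6Mo7O24·4H2O (cat.), 30% H2O2, EtOH, 0 °C → rt
Reagents that add atoms: hydrogen peroxide, OO
Why: Molybdate-catalysed sulfide-to-sulfone oxidation is much faster than epoxidation of the conjugated styrene, so the alkene should survive.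

Step 5
Reactants: 6 (R)-citronellal
Product: 7 (4R)-4,8-dimethylnon-7-en-1-yne
Conditions: dimethyl (1-diazo-2-oxopropyl)phosphonate, K2CO3, MeOH, 0 °C → rt
Reagents that add atoms: dimethyl (1-diazo-2-oxopropyl)phosphonate, CC(=O)C(=[N+]=[N-])P(=O)(OC)OC
Why: Ohira–Bestmann (Seyferth–Gilbert) homologation converts the aldehyde into the terminal alkyne under mild carbonate conditions, and the methyl-bearing centre is β to the carbonyl and cannot epimerise.

Step 6
Reactants: 7 (4R)-4,8-dimethylnon-7-en-1-yne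
Product: 9 (4R)-4-methylhept-6-ynal, via secondary ozonide 8 (not isolated)
Conditions: O3, CH2Cl2, −78 °C (Sudan Red 7B end point); then PPh3, −78 °C → rt
Reagents that add atoms: ozone, [O-][O+]=O
Why: Ozonolysis of the electron-rich trisubstituted alkene is far faster than attack on a terminal alkyne, and the dye end point stops the reaction once the alkene is consumed.

Step 7
Reactants: 5 1-phenyl-5-{[(4E)-5-phenylpent-4-en-1-yl]sulfonyl}-1H-tetrazole; 9 (4R)-4-methylhept-6-ynal
Product: 10 [(1E,5E,9R)-9-methyldodeca-1,5-dien-11-yn-1-yl]benzene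
Conditions: 5, KN(SiMe3)2, DME, −60 °C; then 9, −60 °C → rt
Reagents that add atoms: none
Why: Julia–Kocienski olefination of a 1-phenyltetrazolyl sulfone with a potassium counter-ion in DME should favour the E-alkene, and the sulfonyl carbanion is too weak a base to deprotonate the terminal alkyne.

Step 8
Reactants: 10 [(1E,5E,9R)-9-methyldodeca-1,5-dien-11-yn-1-yl]benzene
Product: 12 (2E,5R,8E,12E)-3,5-dimethyl-13-phenyltrideca-2,8,12-trien-1-ol, via alkenylalane 11 (not isolated)
Conditions: Me3Al (2.5 equiv), Cp2ZrCl2 (0.25 equiv), CH2Cl2, 0 °C → rt; then (CH2O)n, 0 °C → rt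
Reagents that add atoms: trimethylaluminium, C[Al](C)C; paraformaldehyde (as formaldehyde), C=O
Why: Negishi zirconium-catalysed carboalumination adds Me and Al syn across the terminal alkyne with Al on the terminal carbon, and trapping with formaldehyde with retention should give the E-allylic alcohol as one isomer, the internal alkenes being inert.

Step 9
Reactants: 12 (2E,5R,8E,12E)-3,5-dimethyl-13-phenyltrideca-2,8,12-trien-1-ol
Product: 13 [(2S,3S)-3-methyl-3-[(2R,5E,9E)-2-methyl-10-phenyldeca-5,9-dien-1-yl]oxiran-2-yl]methanol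
Conditions: Ti(OiPr)4 (10 mol%), L-(+)-diethyl tartrate (12 mol%), t-BuOOH (2 equiv), 4 Å MS, CH2Cl2, −20 °C
Reagents that add atoms: tert-butyl hydroperoxide, CC(C)(C)OO
Why: Sharpless asymmetric epoxidation acts only on the titanium-bound allylic alcohol, so the distal alkenes are spared, and L-(+)-tartrate should give the (2S,3S)-epoxide, fixing the C–O bond at the future C5 in the sense that is later inverted.

Step 10
Reactants: 13 [(2S,3S)-3-methyl-3-[(2R,5E,9E)-2-methyl-10-phenyldeca-5,9-dien-1-yl]oxiran-2-yl]methanol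
Product: 14 (3S,5R,8E,12E)-3,5-dimethyl-13-phenyltrideca-8,12-diene-1,3-diol
Conditions: NaAlH2(OCH2CH2OMe)2 (Red-Al), THF, 0 °C
Reagents that add atoms: none
Why: Hydroxyl-directed hydride delivery from the bound aluminate to C2 of the 2,3-epoxy alcohol should give the 1,3-diol, and the tertiary C–O bond is not touched, so its configuration is kept.

Step 11
Reactants: 14 (3S,5R,8E,12E)-3,5-dimethyl-13-phenyltrideca-8,12-diene-1,3-diol
Product: 15 (3S,5R,8E,12E)-3-hydroxy-3,5-dimethyl-13-phenyltrideca-8,12-dien-1-yl 4-methylbenzenesulfonate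
Conditions: TsCl, Et3N, DMAP (cat.), CH2Cl2, 0 °C
Reagents that add atoms: 4-methylbenzenesulfonyl chloride, Cc1ccc(cc1)S(Cl)(=O)=O
Why: Sulfonylation is selective for the primary over the tertiary hydroxyl on steric grounds.

Step 12
Reactants: 15 (3S,5R,8E,12E)-3-hydroxy-3,5-dimethyl-13-phenyltrideca-8,12-dien-1-yl 4-methylbenzenesulfonate
Product: 16 (2S)-2-methyl-2-[(2R,5E,9E)-2-methyl-10-phenyldeca-5,9-dien-1-yl]oxetane
Conditions: KOtBu, THF, 0 °C → rt
Reagents that add atoms: none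
Why: Intramolecular Williamson etherification (4-exo-tet) of the tertiary alkoxide onto the primary tosylate closes the oxetane without breaking the C–O bond at the stereocentre.

Step 13
Reactants: 16 (2S)-2-methyl-2-[(2R,5E,9E)-2-methyl-10-phenyldeca-5,9-dien-1-yl]oxetane
Product: 17 (3R,5R,8E,12E)-3-hydroperoxy-3,5-dimethyl-13-phenyltrideca-8,12-dien-1-ol
Conditions: H2O2 (anhydrous, in Et2O, 10 equiv), TMSOTf (0.2 equiv), Et2O, −78 → −20 °C
Reagents that add atoms: hydrogen peroxide, OO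
Why: Lewis acid-promoted perhydrolysis of the strained oxetane takes place at the tertiary carbon by backside attack on a tight ion pair, so the C5 hydroperoxide should form with inversion, and low temperature with excess peroxide suppresses a free cation that could racemise or be captured by the distal alkenes.

Step 14
Reactants: 17 (3R,5R,8E,12E)-3-hydroperoxy-3,5-dimethyl-13-phenyltrideca-8,12-dien-1-ol
Product: 18 (3R,5R,8E,12E)-3-[(2-methoxypropan-2-yl)peroxy]-3,5-dimethyl-13-phenyltrideca-8,12-dien-1-ol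
Conditions: 2-methoxypropene (1.1 equiv), PPTS (5 mol%), CH2Cl2, 0 °C
Reagents that add atoms: 2-methoxypropene, COC(C)=C
Why: Acid-catalysed ketalisation should favour the more acidic, more nucleophilic OOH group over the primary alcohol, giving the monoperoxyketal that masks the hydroperoxide.

Step 15
Reactants: 18 (3R,5R,8E,12E)-3-[(2-methoxypropan-2-yl)peroxy]-3,5-dimethyl-13-phenyltrideca-8,12-dien-1-ol
Product: 19 (3R,5R,8E,12E)-3-[(2-methoxypropan-2-yl)peroxy]-3,5-dimethyl-13-phenyltrideca-8,12-dienal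
Conditions: Dess–Martin periodinane, NaHCO3, CH2Cl2, 0 °C → rt
Reagents that add atoms: none
Why: Buffered Dess–Martin oxidation is neutral and non-nucleophilic, so the acid-labile peroxyketal and the base-sensitive β-peroxy aldehyde should both survive.

Step 16
Reactants: 19 (3R,5R,8E,12E)-3-[(2-methoxypropan-2-yl)peroxy]-3,5-dimethyl-13-phenyltrideca-8,12-dienal
Product: 20 (4R,6R,9E,13E)-4-[(2-methoxypropan-2-yl)peroxy]-4,6-dimethyl-14-phenyltetradeca-9,13-dien-2-ol (both C2 epimers)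
Conditions: MeMgBr, THF, −78 °C
Reagents that add atoms: methylmagnesium bromide, C[Mg]Br
Why: Grignard addition to the aldehyde at −78 °C is far faster than attack on the hindered di-tertiary O–O bond, and the carbinol epimers converge in the next step.

Step 17
Reactants: 20 (4R,6R,9E,13E)-4-[(2-methoxypropan-2-yl)peroxy]-4,6-dimethyl-14-phenyltetradeca-9,13-dien-2-ol
Product: 21 (4R,6R,9E,13E)-4-[(2-methoxypropan-2-yl)peroxy]-4,6-dimethyl-14-phenyltetradeca-9,13-dien-2-one
Conditions: Dess–Martin periodinane, NaHCO3, CH2Cl2, 0 °C → rt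
Reagents that add atoms: none
Why: Buffered Dess–Martin oxidation of the secondary alcohol gives the methyl ketone without base that could eliminate the β-peroxy group.

Step 18
Reactants: 21 (4R,6R,9E,13E)-4-[(2-methoxypropan-2-yl)peroxy]-4,6-dimethyl-14-phenyltetradeca-9,13-dien-2-one
Product: 22 ethyl (2E,5R,7R,10E,14E)-5-[(2-methoxypropan-2-yl)peroxy]-3,5,7-trimethyl-15-phenylpentadeca-2,10,14-trienoate
Conditions: (EtO)2P(O)CH2CO2Et, NaH, THF, 0 °C → rt; Z-isomer removed by chromatography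
Reagents that add atoms: triethyl phosphonoacetate, CCOC(=O)CP(=O)(OCC)OCC
Why: Horner–Wadsworth–Emmons olefination should place the ester trans to the larger neopentyl-type CH2 group (E major), and the stabilised phosphonate anion is a weak enough base to limit enolisation and β-elimination of the peroxide.

Step 19
Reactants: 22 ethyl (2E,5R,7R,10E,14E)-5-[(2-methoxypropan-2-yl)peroxy]-3,5,7-trimethyl-15-phenylpentadeca-2,10,14-trienoate
Product: 23 (2E,5R,7R,10E,14E)-5-[(2-methoxypropan-2-yl)peroxy]-3,5,7-trimethyl-15-phenylpentadeca-2,10,14-trien-1-ol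
Conditions: i-Bu2AlH (2.5 equiv), CH2Cl2, −78 °C; Rochelle salt work-up
Reagents that add atoms: none
Why: 1,2-Reduction of the enoate by i-Bu2AlH at −78 °C should leave the hindered di-tertiary peroxide intact.

Step 20
Reactants: 23 (2E,5R,7R,10E,14E)-5-[(2-methoxypropan-2-yl)peroxy]-3,5,7-trimethyl-15-phenylpentadeca-2,10,14-trien-1-ol
Product: 24 [(2S,3S)-3-{(2R,4R,7E,11E)-2-[(2-methoxypropan-2-yl)peroxy]-2,4-dimethyl-12-phenyldodeca-7,11-dien-1-yl}-3-methyloxiran-2-yl]methanol
Conditions: Ti(OiPr)4 (10 mol%), L-(+)-diethyl tartrate (12 mol%), t-BuOOH (2 equiv), 4 Å MS, CH2Cl2, −20 °C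
Reagents that add atoms: tert-butyl hydroperoxide, CC(C)(C)OO
Why: Sharpless asymmetric epoxidation is reagent-controlled because the C5 centre is remote from the alkene, so L-(+)-tartrate should give the (2S,3S)-epoxide while the peroxyketal and distal alkenes are not substrates.

Step 21
Reactants: 24 [(2S,3S)-3-{(2R,4R,7E,11E)-2-[(2-methoxypropan-2-yl)peroxy]-2,4-dimethyl-12-phenyldodeca-7,11-dien-1-yl}-3-methyloxiran-2-yl]methanol
Product: 26 (1S)-1-[(3R,5R)-3,5-dimethyl-5-[(2R,5E,9E)-2-methyl-10-phenyldeca-5,9-dien-1-yl]-1,2-dioxolan-3-yl]ethane-1,2-diol, via free hydroperoxide 25 (not isolated)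
Conditions: PPTS (0.1 equiv), MeOH, 0 °C; evaporate; then CSA (0.1 equiv), CH2Cl2, 0 °C → rt
Reagents that add atoms: none
Why: Methanolysis of the peroxyketal under PPTS frees hydroperoxide 25, and after methanol is removed CSA protonates the epoxide oxygen so that the terminal oxygen of the OOH group attacks the tertiary epoxide carbon C3 from the face opposite the departing oxygen, forming O2–C3 in an SN2-like displacement. The closest known reaction type is the acid-promoted intramolecular opening of epoxides by hydroperoxides to give cyclic peroxides. The 1,2-dioxolane closes in a 5-exo-tet mode. The new C3 stereocentre is controlled by the epoxide configuration set with L-(+)-tartrate in step 20 and is transferred with inversion, while C5 (step 13) and the carbinol carbon (retention) are untouched. The step needs 5-exo attack at C3 over 6-endo attack at C2 and over external nucleophiles: the tertiary carbon carries the developing positive charge better, C2 is deactivated by the adjacent CH2OH, and methanol is stripped off before the stronger acid is added, which also prevents acetonide formation on the product diol.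

Step 22
Reactants: 26 (1S)-1-[(3R,5R)-3,5-dimethyl-5-[(2R,5E,9E)-2-methyl-10-phenyldeca-5,9-dien-1-yl]-1,2-dioxolan-3-yl]ethane-1,2-diol
Product: 27 (3R,5R)-3,5-dimethyl-5-[(2R,5E,9E)-2-methyl-10-phenyldeca-5,9-dien-1-yl]-1,2-dioxolane-3-carbaldehyde
Conditions: NaIO4, THF/H2O (pH 7 buffer), 0 °C → rt
Reagents that add atoms: none
Why: Periodate glycol cleavage excises the terminal carbon under neutral conditions, and the quaternary C3 has no α-hydrogen to epimerise.

Step 23
Reactants: 27 (3R,5R)-3,5-dimethyl-5-[(2R,5E,9E)-2-methyl-10-phenyldeca-5,9-dien-1-yl]-1,2-dioxolane-3-carbaldehyde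
Product: 28 (3R,5R)-3-(2-methoxyethenyl)-3,5-dimethyl-5-[(2R,5E,9E)-2-methyl-10-phenyldeca-5,9-dien-1-yl]-1,2-dioxolane (E/Z mixture)
Conditions: Ph3P(CH2OMe)Cl, KN(SiMe3)2, THF, −78 → 0 °C
Reagents that add atoms: (methoxymethyl)triphenylphosphonium chloride, [Cl-].COC[P+](c1ccccc1)(c1ccccc1)c1ccccc1
Why: Wittig olefination with the methoxymethylene ylide homologates the non-enolisable aldehyde, the hindered di-tertiary dioxolane O–O bond should resist the ylide, and the enol ether geometry is inconsequential.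

Step 24
Reactants: 28 (3R,5R)-3-(2-methoxyethenyl)-3,5-dimethyl-5-[(2R,5E,9E)-2-methyl-10-phenyldeca-5,9-dien-1-yl]-1,2-dioxolane
Product: 29 2-[(3R,5R)-3,5-dimethyl-5-[(2R,5E,9E)-2-methyl-10-phenyldeca-5,9-dien-1-yl]-1,2-dioxolan-3-yl]acetaldehyde
Conditions: p-TsOH·H2O (cat.), acetone/H2O, rt
Reagents that add atoms: water, O
Why: Acid-catalysed enol ether hydrolysis proceeds through the oxocarbenium ion and hemiacetal, the dialkyl peroxide is acid-stable, and the acidic medium avoids base-induced β-elimination of the β-peroxy aldehyde.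

Step 25
Reactants: 29 2-[(3R,5R)-3,5-dimethyl-5-[(2R,5E,9E)-2-methyl-10-phenyldeca-5,9-dien-1-yl]-1,2-dioxolan-3-yl]acetaldehyde
Product: 30 2-[(3R,5R)-3,5-dimethyl-5-[(2R,5E,9E)-2-methyl-10-phenyldeca-5,9-dien-1-yl]-1,2-dioxolan-3-yl]acetic acid
Conditions: NaClO2, NaH2PO4, 2-methyl-2-butene (excess), t-BuOH/H2O, 0 °C → rt
Reagents that add atoms: sodium chlorite, [Na+].[O-]Cl=O
Why: Pinnick oxidation converts the aldehyde to the acid under mildly acidic conditions, the alkene scavenger removes HOCl before it can reach the two chain alkenes, and no stereocentre is touched.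

## Compound list

1 | rac-1-phenylprop-2-en-1-ol | C=CC(O)c1ccccc1 | starting material
2 | ethyl (4E)-5-phenylpent-4-enoate | CCOC(=O)CC/C=C/c1ccccc1 | intermediate
3 | (4E)-5-phenylpent-4-en-1-ol | OCCC/C=C/c1ccccc1 | intermediate
4 | 1-phenyl-5-{[(4E)-5-phenylpent-4-en-1-yl]sulfanyl}-1H-tetrazole | c1ccccc1-n1nnnc1SCCC/C=C/c1ccccc1 | intermediate
5 | 1-phenyl-5-{[(4E)-5-phenylpent-4-en-1-yl]sulfonyl}-1H-tetrazole | c1ccccc1-n1nnnc1S(=O)(=O)CCC/C=C/c1ccccc1 | intermediate
6 | (R)-citronellal | C[C@H](CCC=C(C)C)CC=O | starting material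
7 | (4R)-4,8-dimethylnon-7-en-1-yne | C[C@H](CCC=C(C)C)CC#C | intermediate
8 | 3,3-dimethyl-5-[(3R)-3-methylhex-5-yn-1-yl]-1,2,4-trioxolane (secondary ozonide) | C[C@H](CCC1OOC(C)(C)O1)CC#C | intermediate
9 | (4R)-4-methylhept-6-ynal | C[C@H](CCC=O)CC#C | intermediate
10 | [(1E,5E,9R)-9-methyldodeca-1,5-dien-11-yn-1-yl]benzene | C[C@H](CC/C=C/CC/C=C/c1ccccc1)CC#C | intermediate
11 | dimethyl[(1E,4R,7E,11E)-2,4-dimethyl-12-phenyldodeca-1,7,11-trien-1-yl]alumane | C[C@H](CC/C=C/CC/C=C/c1ccccc1)C/C(C)=C/[Al](C)C | intermediate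
12 | (2E,5R,8E,12E)-3,5-dimethyl-13-phenyltrideca-2,8,12-trien-1-ol | C[C@H](CC/C=C/CC/C=C/c1ccccc1)C/C(C)=C/CO | intermediate
13 | [(2S,3S)-3-methyl-3-[(2R,5E,9E)-2-methyl-10-phenyldeca-5,9-dien-1-yl]oxiran-2-yl]methanol | C[C@H](CC/C=C/CC/C=C/c1ccccc1)C[C@@]1(C)[C@H](CO)O1 | intermediate
14 | (3S,5R,8E,12E)-3,5-dimethyl-13-phenyltrideca-8,12-diene-1,3-diol | C[C@H](CC/C=C/CC/C=C/c1ccccc1)C[C@](C)(O)CCO | intermediate
15 | (3S,5R,8E,12E)-3-hydroxy-3,5-dimethyl-13-phenyltrideca-8,12-dien-1-yl 4-methylbenzenesulfonate | C[C@H](CC/C=C/CC/C=C/c1ccccc1)C[C@](C)(O)CCOS(=O)(=O)c1ccc(C)cc1 | intermediate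
16 | (2S)-2-methyl-2-[(2R,5E,9E)-2-methyl-10-phenyldeca-5,9-dien-1-yl]oxetane | C[C@H](CC/C=C/CC/C=C/c1ccccc1)C[C@@]1(C)CCO1 | intermediate
17 | (3R,5R,8E,12E)-3-hydroperoxy-3,5-dimethyl-13-phenyltrideca-8,12-dien-1-ol | C[C@H](CC/C=C/CC/C=C/c1ccccc1)C[C@@](C)(OO)CCO | intermediate
18 | (3R,5R,8E,12E)-3-[(2-methoxypropan-2-yl)peroxy]-3,5-dimethyl-13-phenyltrideca-8,12-dien-1-ol | C[C@H](CC/C=C/CC/C=C/c1ccccc1)C[C@@](C)(OOC(C)(C)OC)CCO | intermediate
19 | (3R,5R,8E,12E)-3-[(2-methoxypropan-2-yl)peroxy]-3,5-dimethyl-13-phenyltrideca-8,12-dienal | C[C@H](CC/C=C/CC/C=C/c1ccccc1)C[C@@](C)(OOC(C)(C)OC)CC=O | intermediate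
20 | (4R,6R,9E,13E)-4-[(2-methoxypropan-2-yl)peroxy]-4,6-dimethyl-14-phenyltetradeca-9,13-dien-2-ol (C2 epimers) | C[C@H](CC/C=C/CC/C=C/c1ccccc1)C[C@@](C)(OOC(C)(C)OC)CC(C)O | intermediate
21 | (4R,6R,9E,13E)-4-[(2-methoxypropan-2-yl)peroxy]-4,6-dimethyl-14-phenyltetradeca-9,13-dien-2-one | C[C@H](CC/C=C/CC/C=C/c1ccccc1)C[C@@](C)(OOC(C)(C)OC)CC(C)=O | intermediate
22 | ethyl (2E,5R,7R,10E,14E)-5-[(2-methoxypropan-2-yl)peroxy]-3,5,7-trimethyl-15-phenylpentadeca-2,10,14-trienoate | C[C@H](CC/C=C/CC/C=C/c1ccccc1)C[C@@](C)(OOC(C)(C)OC)C/C(C)=C/C(=O)OCC | intermediate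
23 | (2E,5R,7R,10E,14E)-5-[(2-methoxypropan-2-yl)peroxy]-3,5,7-trimethyl-15-phenylpentadeca-2,10,14-trien-1-ol | C[C@H](CC/C=C/CC/C=C/c1ccccc1)C[C@@](C)(OOC(C)(C)OC)C/C(C)=C/CO | intermediate
24 | [(2S,3S)-3-{(2R,4R,7E,11E)-2-[(2-methoxypropan-2-yl)peroxy]-2,4-dimethyl-12-phenyldodeca-7,11-dien-1-yl}-3-methyloxiran-2-yl]methanol | C[C@H](CC/C=C/CC/C=C/c1ccccc1)C[C@@](C)(OOC(C)(C)OC)C[C@@]1(C)[C@H](CO)O1 | intermediate
25 | [(2S,3S)-3-[(2R,4R,7E,11E)-2-hydroperoxy-2,4-dimethyl-12-phenyldodeca-7,11-dien-1-yl]-3-methyloxiran-2-yl]methanol | C[C@H](CC/C=C/CC/C=C/c1ccccc1)C[C@@](C)(OO)C[C@@]1(C)[C@H](CO)O1 | intermediate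
26 | (1S)-1-[(3R,5R)-3,5-dimethyl-5-[(2R,5E,9E)-2-methyl-10-phenyldeca-5,9-dien-1-yl]-1,2-dioxolan-3-yl]ethane-1,2-diol | C[C@H](CC/C=C/CC/C=C/c1ccccc1)C[C@]1(C)C[C@](C)([C@@H](O)CO)OO1 | intermediate
27 | (3R,5R)-3,5-dimethyl-5-[(2R,5E,9E)-2-methyl-10-phenyldeca-5,9-dien-1-yl]-1,2-dioxolane-3-carbaldehyde | C[C@H](CC/C=C/CC/C=C/c1ccccc1)C[C@]1(C)C[C@](C)(C=O)OO1 | intermediate
28 | (3R,5R)-3-(2-methoxyethenyl)-3,5-dimethyl-5-[(2R,5E,9E)-2-methyl-10-phenyldeca-5,9-dien-1-yl]-1,2-dioxolane (E/Z mixture) | C[C@H](CC/C=C/CC/C=C/c1ccccc1)C[C@]1(C)C[C@](C)(C=COC)OO1 | intermediate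
29 | 2-[(3R,5R)-3,5-dimethyl-5-[(2R,5E,9E)-2-methyl-10-phenyldeca-5,9-dien-1-yl]-1,2-dioxolan-3-yl]acetaldehyde | C[C@H](CC/C=C/CC/C=C/c1ccccc1)C[C@]1(C)C[C@](C)(CC=O)OO1 | intermediate
30 | 2-[(3R,5R)-3,5-dimethyl-5-[(2R,5E,9E)-2-methyl-10-phenyldeca-5,9-dien-1-yl]-1,2-dioxolan-3-yl]acetic acid | C[C@H](CC/C=C/CC/C=C/c1ccccc1)C[C@]1(C)C[C@](C)(CC(=O)O)OO1 | target

## Step count and risks

Total step count: 25. Longest linear sequence: 23 steps (steps 1–4, then 7–25, from 1); the citronellal branch runs 21 steps (5, 6, then 7–25).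

Most likely to fail:

**Step 18 (olefination of the β-peroxy ketone).** Enolisation of the hindered ketone toward the peroxide-bearing carbon can trigger β-elimination of the peroxy group faster than the slow addition of the phosphonate anion, and E/Z control may be incomplete. The fallback sets out from 21, gives up the olefination and rejoins the route at 30. Treatment of 21 with p-TsOH in MeOH should exchange the peroxyketal to give (4R,6R,9E,13E)-4-hydroperoxy-4,6-dimethyl-14-phenyltetradeca-9,13-dien-2-one F1, which closes and ketalises in the same flask to (5R)-3-methoxy-3,5-dimethyl-5-[(2R,5E,9E)-2-methyl-10-phenyldeca-5,9-dien-1-yl]-1,2-dioxolane F2 (both C3 epimers). Ionisation of F2 with TiCl4 in CH2Cl2 at −78 °C and capture by 1-methoxy-1-(trimethylsilyloxy)ethene should give methyl 2-[(3R,5R)-3,5-dimethyl-5-[(2R,5E,9E)-2-methyl-10-phenyldeca-5,9-dien-1-yl]-1,2-dioxolan-3-yl]acetate F3 together with its (3S,5R)-epimer F4, to be separated by chromatography. LiOH in aqueous THF then converts F3 into 30. C3 is then set by substrate bias and separation instead of by the epoxide.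

**Step 21 (key ring closure).** The tertiary epoxide carbon may ionise ahead of ring closure, which would erode configuration at C3, allow a hydride shift, or let an external nucleophile or the 6-endo pathway compete. The fallback sets out from 22 and rejoins at 30. Aqueous AcOH in THF should unmask ethyl (2E,5R,7R,10E,14E)-5-hydroperoxy-3,5,7-trimethyl-15-phenylpentadeca-2,10,14-trienoate F5. Et2NH in CF3CH2OH should then promote a 5-exo intramolecular peroxy-Michael addition to give ethyl 2-[(3R,5R)-3,5-dimethyl-5-[(2R,5E,9E)-2-methyl-10-phenyldeca-5,9-dien-1-yl]-1,2-dioxolan-3-yl]acetate F6 and its (3S,5R)-epimer F7. After chromatographic separation, LiOH in aqueous THF converts F6 into 30.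

**Step 23 (Wittig homologation next to the peroxide).** The ylide may attack the O–O bond, or the adduct alkoxide next to the peroxide carbon may fragment, in competition with slow olefination of the neopentyl-type aldehyde. The fallback sets out from 27 and rejoins at 30 by Arndt–Eistert homologation. Pinnick oxidation of 27 should give (3R,5R)-3,5-dimethyl-5-[(2R,5E,9E)-2-methyl-10-phenyldeca-5,9-dien-1-yl]-1,2-dioxolane-3-carboxylic acid F8. Isobutyl chloroformate and Et3N in THF at −20 °C give the mixed isobutyl carbonic anhydride F9. Ethereal CH2N2 gives 2-diazo-1-[(3R,5R)-3,5-dimethyl-5-[(2R,5E,9E)-2-methyl-10-phenyldeca-5,9-dien-1-yl]-1,2-dioxolan-3-yl]ethan-1-one F10. Wolff rearrangement (PhCO2Ag cat., Et3N, THF/H2O) should then deliver 30 with retention at the migrating C3.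

## Further compounds

F1 | step 18 | (4R,6R,9E,13E)-4-hydroperoxy-4,6-dimethyl-14-phenyltetradeca-9,13-dien-2-one | C[C@H](CC/C=C/CC/C=C/c1ccccc1)C[C@@](C)(OO)CC(C)=O
F2 | step 18 | (5R)-3-methoxy-3,5-dimethyl-5-[(2R,5E,9E)-2-methyl-10-phenyldeca-5,9-dien-1-yl]-1,2-dioxolane (C3 epimers) | C[C@H](CC/C=C/CC/C=C/c1ccccc1)C[C@]1(C)CC(C)(OC)OO1
F3 | step 18 | methyl 2-[(3R,5R)-3,5-dimethyl-5-[(2R,5E,9E)-2-methyl-10-phenyldeca-5,9-dien-1-yl]-1,2-dioxolan-3-yl]acetate | C[C@H](CC/C=C/CC/C=C/c1ccccc1)C[C@]1(C)C[C@](C)(CC(=O)OC)OO1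
F4 | step 18 | methyl 2-[(3S,5R)-3,5-dimethyl-5-[(2R,5E,9E)-2-methyl-10-phenyldeca-5,9-dien-1-yl]-1,2-dioxolan-3-yl]acetate | C[C@H](CC/C=C/CC/C=C/c1ccccc1)C[C@]1(C)C[C@@](C)(CC(=O)OC)OO1
F5 | step 21 | ethyl (2E,5R,7R,10E,14E)-5-hydroperoxy-3,5,7-trimethyl-15-phenylpentadeca-2,10,14-trienoate | C[C@H](CC/C=C/CC/C=C/c1ccccc1)C[C@@](C)(OO)C/C(C)=C/C(=O)OCC
F6 | step 21 | ethyl 2-[(3R,5R)-3,5-dimethyl-5-[(2R,5E,9E)-2-methyl-10-phenyldeca-5,9-dien-1-yl]-1,2-dioxolan-3-yl]acetate | C[C@H](CC/C=C/CC/C=C/c1ccccc1)C[C@]1(C)C[C@](C)(CC(=O)OCC)OO1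
F7 | step 21 | ethyl 2-[(3S,5R)-3,5-dimethyl-5-[(2R,5E,9E)-2-methyl-10-phenyldeca-5,9-dien-1-yl]-1,2-dioxolan-3-yl]acetate | C[C@H](CC/C=C/CC/C=C/c1ccccc1)C[C@]1(C)C[C@@](C)(CC(=O)OCC)OO1
F8 | step 23 | (3R,5R)-3,5-dimethyl-5-[(2R,5E,9E)-2-methyl-10-phenyldeca-5,9-dien-1-yl]-1,2-dioxolane-3-carboxylic acid | C[C@H](CC/C=C/CC/C=C/c1ccccc1)C[C@]1(C)C[C@](C)(C(=O)O)OO1
F9 | step 23 | (3R,5R)-3,5-dimethyl-5-[(2R,5E,9E)-2-methyl-10-phenyldeca-5,9-dien-1-yl]-1,2-dioxolane-3-carboxylic isobutyl carbonic anhydride | C[C@H](CC/C=C/CC/C=C/c1ccccc1)C[C@]1(C)C[C@](C)(C(=O)OC(=O)OCC(C)C)OO1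
F10 | step 23 | 2-diazo-1-[(3R,5R)-3,5-dimethyl-5-[(2R,5E,9E)-2-methyl-10-phenyldeca-5,9-dien-1-yl]-1,2-dioxolan-3-yl]ethan-1-one | C[C@H](CC/C=C/CC/C=C/c1ccccc1)C[C@]1(C)C[C@](C)(C(=O)C=[N+]=[N-])OO1
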